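The data were generated by integration with made-up constants, and the scatter is random.

The south-east flask holds 3.00 times the free catalyst of the north-west flask, and the question is how much of that ratio reaches the rate.

| flask | starting material | reagent | free catalyst | time |
|---|---|---|---|---|
| north-west | 0.500 M | 0.550 M | 0.0500 M |  |
| south | 1.50 M | 0.550 M | 0.0500 M |  |
| south-east | 0.500 M | 0.550 M | 0.150 M |  |
| north-east | 0.250 M | 0.280 M | 0.0500 M | 5.0 min |

- north-west run (time / min: [starting material] / M): 0.20: 0.4952; 0.34: 0.4926; 0.58: 0.4841; 1.0: 0.4688; 1.7: 0.4420; 2.9: 0.3853; 5.0: 0.2791
- south run (time / min: [starting material] / M): 0.20: 1.4806; 0.34: 1.4662; 0.58: 1.4333; 1.0: 1.3617; 1.7: 1.2161; 2.9: 1.0410; 5.0: 0.9615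
- south-east run (time / min: [starting material] / M): 0.20: 0.4894; 0.34: 0.4817; 0.58: 0.4635; 1.0: 0.4351; 1.7: 0.3894; 2.9: 0.3106; 5.0: 0.2062

(scatter of a reading: 0.002 M)

1. apparent order in [free catalyst] of the starting rate, round the charge of the north-west run (the rate where two percent of its starting material have turned into target)
2. apparent order in [starting material] of the starting rate, round the charge of the north-west run (the rate where two percent of its starting material have turned into target) (one fixed amount of target, the same in the runs compared)
3. starting material in the north-east run at 5.0 min, as a share of the starting material charged

- Overall: starting material + reagent -> target, with free catalyst as catalyst.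
- Constant volume, constant temperature.
- "The second partner" is reagent.
- An order is taken over about fifteen percent of the charge, up and down.

1. Before 0.20 min: we assume the catalyst has finished whatever it does with itself. We cannot see this, but we can read how much work each charge does.

2. The first minute: the north-west flask has lost 6.24% of its starting material by 1.0 min. We divide that fraction per minute by the mean fraction left and the mean reagent, which gives the turnover constant 0.121 M⁻¹ min⁻¹, read with a scatter of about 6.41%.

3. Like amounts of target: the south-east flask has lost 7.30% by 0.58 min, so its constant is 0.246 M⁻¹ min⁻¹. That gives an order of 0.648 in free catalyst, but across the whole tripling; no run lies inside the narrower asked span. The south flask has lost 2.25% by 0.34 min, so its constant is 0.126 M⁻¹ min⁻¹, and the order in starting material, across the tripling of that charge, reads 1.04.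

4. Later: between 1.0 min and 2.9 min the north-west constant reads 0.216 M⁻¹ min⁻¹, higher than the first-minute reading, which we take as target speeding its own making (autocatalysis).

5. The end: by 5.0 min the south flask has used 97.9% of its reagent, the limiting reagent there.

6. The north-east flask has the north-west catalyst charge, so we carry the first-minute constant over. A first pass gives a lost fraction of 16.9%; using mean values gives 14.3%, so we expect 85.7% left.

The forecast gives 0.6, 1 and 84.7%, lower than ours on free catalyst and on the share left. Its ground on free catalyst: “only the background path responds to catalyst”.

The flask gives 0.73, 1.0 and 84.8%.

    2 free catalyst ⇌ catalyst dimer, settled at all times (170.0 M⁻¹)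
    free catalyst + starting material + reagent → target + free catalyst (11.04 M⁻² min⁻¹)
    starting material + reagent + target → 2 target (1.830 M⁻² min⁻¹)
    free catalyst + impurity → spent catalyst

The turnover constants gave 0.648 across the tripling, while round the north-west charge the order is higher, 0.73. The impurity, 0.0171 M, takes 34.2% of the north-west catalyst charge but 11.4% of the south-east one. With that passing into spent catalyst taken away, the north-west order falls from 0.73 to 0.49.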